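**Plan**
- Retrosynthesis: the two galloyl ester C–O bonds are cut first. Ring A is then cut at C5–C6, C7–C8 and C4a–C5, giving a silyl ynol ether (upper unit) and a dihydropyranyl diazo ketone (ring C with ring B).
- The ynol ether is cut at upper C2–C3 (chiral allenylindium plus an arylacetaldehyde). The diazo ketone goes back through a methyl ketone and a ketene acetal phosphate to a δ-lactone, cut at lower C2–C3 (alkoxyallylation of an aryl aldehyde).
- Enabling feature: ring A is a pentasubstituted phloroglucinol. Oxygen-bearing C5 and C7 flank C6 (which holds upper C2), C8 is unsubstituted, and C4a/C8a also belong to pyran ring C. Its six carbons therefore map onto a dihydropyranyl ketene (C5, C8, C8a, C4a) and an oxygen-polarised alkyne (C6, C7).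
- Forward: rings B, B′, A′ and the galloyl rings are bought as arenes. Ring C is closed first (lactol), ring A last. Then follow silyl-to-benzyl exchange, acetal removal, double galloylation and global hydrogenolysis.
- Stereochemistry: lower C2/C3 (R,R) come from a syn-selective alkoxyallylation. Upper C2 (R) comes from a catalytic asymmetric alkynylation relayed through an axially chiral allenylindium. Upper C3 (S) comes from the anti-selective closed transition state of that addition. The ring-A-forming step creates no stereocentre.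

Key step: step 16

Abbreviations: ArG = 3,4,5-tris(benzyloxy)phenyl; ArP = 2,4,6-tris(benzyloxy)phenyl; MOM = methoxymethyl; TIPS = triisopropylsilyl; Ipc = isopinocampheyl.

Assumption: 5 and 31 are purchased as such, and the facial sense of the two reagent-controlled steps (4 and 10) is taken from the usual models for these reagents; if an assay showed the opposite sense, the antipodal ligand or borane would be used.

**Route**

Step 1
Reactants: 1 2,4,6-trihydroxybenzaldehyde
Product: 2 2,4,6-tris(benzyloxy)benzaldehyde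
Conditions: BnBr (3.6 equiv), K2CO3, DMF, 60 °C
Reagents that add atoms: benzyl bromide, BrCc1ccccc1
Why: Williamson ether synthesis on the three phenoxides, the formyl group lowering ring nucleophilicity enough that C-benzylation should stay minor.

Step 2
Reactants: 2 2,4,6-tris(benzyloxy)benzaldehyde
Product: 3 1,3,5-tris(benzyloxy)-2-(2-methoxyethenyl)benzene (E/Z mixture)
Conditions: Ph3P(CH2OMe)Cl, KOt-Bu, THF, 0 °C → rt
Reagents that add atoms: (methoxymethyl)triphenylphosphonium chloride, COC[P+](c1ccccc1)(c1ccccc1)c1ccccc1.[Cl-]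
Why: Wittig olefination with the methoxymethylene ylide should give the enol ether, both geometric isomers being equivalent for the next step.

Step 3
Reactants: 3 1,3,5-tris(benzyloxy)-2-(2-methoxyethenyl)benzene
Product: 4 2-[2,4,6-tris(benzyloxy)phenyl]acetaldehyde
Conditions: 2 M aq HCl, THF, rt; used crude
Reagents that add atoms: water, O
Why: Acid-catalysed enol ether hydrolysis (C-protonation, hydration, loss of methanol) unmasks the one-carbon-homologated arylacetaldehyde, which is used at once because it is prone to self-aldolisation.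

Step 4
Reactants: 5 3,4,5-tris(benzyloxy)benzaldehyde
Product: 6 (S)-1-ArG-3-(trimethylsilyl)prop-2-yn-1-ol
Conditions: trimethylsilylacetylene, Me2Zn, (R,R)-ProPhenol (10 mol %), Ph3PO (20 mol %), toluene, 0 °C
Reagents that add atoms: trimethylsilylacetylene, C#C[Si](C)(C)C
Why: Catalytic enantioselective alkynylation of an aromatic aldehyde by a dinuclear zinc–ProPhenol alkynylzinc complex, which should deliver the alkynyl group to the Re face and set the carbinol centre as S.

Step 5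
Reactants: 6 (S)-1-ArG-3-(trimethylsilyl)prop-2-yn-1-ol
Product: 7 (S)-1-ArG-3-(trimethylsilyl)prop-2-yn-1-yl methanesulfonate
Conditions: MsCl, Et3N, CH2Cl2, −78 °C; cold work-up, used without purification
Reagents that add atoms: methanesulfonyl chloride, CS(=O)(=O)Cl
Why: O-sulfonylation of the secondary alcohol forms only the O–S bond, so the configuration at carbon is retained.

Step 6
Reactants: 7 (S)-1-ArG-3-(trimethylsilyl)prop-2-yn-1-yl methanesulfonate; 4 2-[2,4,6-tris(benzyloxy)phenyl]acetaldehyde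
Product: 9 (2S,3R)-1-ArP-3-ArG-5-(trimethylsilyl)pent-4-yn-2-ol, via allenylindium 8 (not isolated)
Conditions: Pd(OAc)2 (5 mol %), PPh3 (5 mol %), InI (1.5 equiv), THF–HMPA (3:1), 0 °C → rt
Reagents that add atoms: none
Why: Marshall–Tamaru propargylation, in which zerovalent palladium displaces the mesylate anti (SN2′), InI turns the allenylpalladium into allenylindium 8 with retention and 8 adds to the aldehyde through a closed SE2′ transition state syn to indium, so that upper C2 is fixed by the mesylate configuration (net inversion) and upper C3 by the anti preference of that transition state.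

Step 7
Reactants: 9 (2S,3R)-1-ArP-3-ArG-5-(trimethylsilyl)pent-4-yn-2-ol
Product: 10 [(3R,4S)-4-(methoxymethoxy)-5-ArP-3-ArG-pent-1-yn-1-yl]trimethylsilane
Conditions: MOMCl, i-Pr2NEt, CH2Cl2, 0 → 40 °C
Reagents that add atoms: chloromethyl methyl ether, COCCl
Why: Acetal protection by O-alkylation with the oxocarbenium ion of the chloro ether, MOM being chosen because it should survive organolithium, peroxide, fluoride and the thermal ring-A step and fall to mild acid at the end.

Step 8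
Reactants: 10 [(3R,4S)-4-(methoxymethoxy)-5-ArP-3-ArG-pent-1-yn-1-yl]trimethylsilane
Product: 11 (3S,4S)-4-(methoxymethoxy)-5-ArP-3-ArG-pent-1-yne
Conditions: K2CO3 (0.2 equiv), MeOH–THF, rt
Reagents that add atoms: none
Why: Methoxide-catalysed protodesilylation of the alkynylsilane frees the terminal alkyne, and the mild base and short time should spare the propargylic benzylic C–H (the descriptor at C3 changes only because the CIP ranking of the alkyne changes).

Step 9
Reactants: 11 (3S,4S)-4-(methoxymethoxy)-5-ArP-3-ArG-pent-1-yne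
Product: 14 triisopropyl{[(3R,4S)-4-(methoxymethoxy)-5-ArP-3-ArG-pent-1-yn-1-yl]oxy}silane, via lithium acetylide 12 (not isolated), via lithium ynolate 13 (not isolated)
Conditions: n-BuLi, THF, −78 °C; LiOOt-Bu (from t-BuOOH and LiN(SiMe3)2), −78 → 0 °C; TIPSOTf, −78 °C → rt
Reagents that add atoms: tert-butyl hydroperoxide, CC(C)(C)OO; triisopropylsilyl trifluoromethanesulfonate, CC(C)[Si](C(C)C)(C(C)C)OS(=O)(=O)C(F)(F)F
Why: Electrophilic oxygen transfer from lithium tert-butyl peroxide to the lithium acetylide (acetylide oxidation) gives the lithium ynolate, which the bulky silyl triflate should trap on oxygen as the silyl ynol ether without involving the stereocentres.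

Step 10
Reactants: 5 3,4,5-tris(benzyloxy)benzaldehyde
Product: 15 (1R,2R)-2-(methoxymethoxy)-1-ArG-but-3-en-1-ol
Conditions: allyl methoxymethyl ether, s-BuLi, THF, −78 °C; (−)-Ipc2BOMe; BF3·OEt2; then 5, −78 °C; NaOH, H2O2, 0 °C → rt
Reagents that add atoms: allyl methoxymethyl ether, COCOCC=C
Why: Brown alkoxyallylation through a chair Zimmerman–Traxler transition state, in which the Z geometry of the γ-alkoxyallylborane gives the syn 1,2-dioxygen pattern and the isopinocampheyl groups direct attack to the Si face of the aldehyde, so that both lower-unit centres are set as (R,R) with the two oxygens already differentiated.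

Step 11
Reactants: 15 (1R,2R)-2-(methoxymethoxy)-1-ArG-but-3-en-1-ol
Product: 16 (5R,6R)-5-(methoxymethoxy)-6-ArG-oxan-2-ol (both anomers)
Conditions: Rh(acac)(CO)2 (1 mol %), Xantphos (2 mol %), CO/H2 (1:1, 10 bar), toluene, 70 °C
Reagents that add atoms: carbon monoxide, [C-]#[O+]
Why: Rhodium-catalysed hydroformylation with a wide-bite-angle diphosphine is linear-selective for the terminal alkene, and the δ-hydroxy aldehyde should close ring C spontaneously as the six-membered lactol because only the benzylic hydroxyl is free.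

Step 12
Reactants: 16 (5R,6R)-5-(methoxymethoxy)-6-ArG-oxan-2-ol
Product: 17 (5R,6R)-5-(methoxymethoxy)-6-ArG-oxan-2-one
Conditions: TEMPO (10 mol %), PhI(OAc)2, CH2Cl2, rt
Reagents that add atoms: none
Why: Oxoammonium (TEMPO) oxidation of a lactol to the lactone under near-neutral conditions that should leave the electron-rich aryl ethers and both stereocentres alone.

Step 13
Reactants: 17 (5R,6R)-5-(methoxymethoxy)-6-ArG-oxan-2-one
Product: 18 (2R,3R)-3-(methoxymethoxy)-2-ArG-3,4-dihydro-2H-pyran-6-yl diphenyl phosphate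
Conditions: KN(SiMe3)2, (PhO)2P(O)Cl, THF–HMPA, −78 °C
Reagents that add atoms: diphenyl chlorophosphate, O=P(Cl)(Oc1ccccc1)Oc1ccccc1
Why: Kinetic enolisation of the δ-lactone and O-phosphorylation give the cyclic ketene acetal phosphate as a vinyl electrophile, the MOM-oxy group sitting γ to the carbonyl where it cannot be eliminated.

Step 14
Reactants: 18 (2R,3R)-3-(methoxymethoxy)-2-ArG-3,4-dihydro-2H-pyran-6-yl diphenyl phosphate
Product: 20 1-[(2R,3R)-3-(methoxymethoxy)-2-ArG-3,4-dihydro-2H-pyran-6-yl]ethan-1-one, via ethoxyvinyl diene 19 (not isolated)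
Conditions: Bu3SnC(OEt)=CH2, Pd(PPh3)4 (5 mol %), LiCl, THF, 65 °C; then 0.5 M aq HCl, THF, 0 °C
Reagents that add atoms: tributyl(1-ethoxyvinyl)stannane, CCCC[Sn](CCCC)(CCCC)C(=C)OCC; water, O
Why: Stille coupling of the ketene acetal phosphate with the acyl-anion equivalent 1-ethoxyvinylstannane, followed by mild acid hydrolysis of the more basic acyclic enol ether of 19, which should spare the ring enol ether because it becomes part of an acceptor-substituted α-alkoxy enone.

Step 15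
Reactants: 20 1-[(2R,3R)-3-(methoxymethoxy)-2-ArG-3,4-dihydro-2H-pyran-6-yl]ethan-1-one
Product: 22 2-diazo-1-[(2R,3R)-3-(methoxymethoxy)-2-ArG-3,4-dihydro-2H-pyran-6-yl]ethan-1-one, via trifluoroacetyl diketone 21 (not isolated)
Conditions: LiN(SiMe3)2, THF, −78 °C; CF3CO2CH2CF3; dilute HCl work-up; then MsN3, Et3N, H2O (1 equiv), MeCN, rt
Reagents that add atoms: methanesulfonyl azide, CS(=O)(=O)N=[N+]=[N-]
Why: Detrifluoroacetylative Regitz-type diazo transfer, in which Claisen trifluoroacetylation of the kinetic methyl enolate activates the methyl group and the sulfonyl azide then transfers N2 with loss of the trifluoroacetyl group, the standard access to α,β-unsaturated diazo ketones that avoids diazomethane and acid chlorides.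

Step 16
Reactants: 22 2-diazo-1-[(2R,3R)-3-(methoxymethoxy)-2-ArG-3,4-dihydro-2H-pyran-6-yl]ethan-1-one; 14 triisopropyl{[(3R,4S)-4-(methoxymethoxy)-5-ArP-3-ArG-pent-1-yn-1-yl]oxy}silane
Product: 27 (2R,3R)-6-[(1R,2S)-2-(methoxymethoxy)-3-ArP-1-ArG-propyl]-3-(methoxymethoxy)-2-ArG-7-[(triisopropylsilyl)oxy]chroman-5-ol, via vinylketene 23 (not isolated), via cyclobutenone 24 (not isolated), via dienylketene 25 (not isolated), via cyclohexadienone 26 (not isolated)
Conditions: 14 (1.2 equiv), degassed toluene (0.02 M), hν (365 nm, Pyrex), rt; then 90 °C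
Reagents that add atoms: none
Why: Light expels N2 from 22 and the Wolff shift moves the dihydropyranyl group to the former diazo carbon, giving vinylketene 23, whose electrophilic ketene carbon is attacked by the oxygen-remote carbon of the polarised ynol ether 14 in a regiospecific [2+2] cycloaddition to cyclobutenone 24. Heating opens 24 by a reversible conrotatory 4π electrocyclic reaction to dienylketene 25, and the isomer with ketene and dihydropyranyl group cis closes ring A by a thermal disrotatory 6π electrocyclisation between the ketene carbon and pyran C5 (bond C4a–C5), after which cyclohexadienone 26 enolises to the aromatic phenol 27. The closest known reaction type is the photochemical-Wolff variant of the Danheiser benzannulation of unsaturated α-diazo ketones with silyl ynol ethers, applied here to a ketone whose alkene is a cyclic enol ether. The atom mapping is fixed by the mechanism (ketene carbon to C5 with a free hydroxyl, alkyne carbons to C6 bearing upper C2 and to C7 bearing OTIPS, diazo carbon to C8, enol-ether carbons to C8a and C4a), so no C6/C8 regioisomer can arise. No stereocentre is created, and the four existing ones sit on sp3 carbons outside the reacting π system in a neutral medium, so they should be carried through unchanged. The step needs the head-to-tail sense of the [2+2] addition, secured by the oxygen-polarised alkyne, and capture of the ketene by the alkyne ahead of dimerisation or acylation of the product phenol, favoured by a small excess of the strongly nucleophilic ynol ether and the low stationary ketene concentration under slow photolysis.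

Step 17
Reactants: 27 (2R,3R)-6-[(1R,2S)-2-(methoxymethoxy)-3-ArP-1-ArG-propyl]-3-(methoxymethoxy)-2-ArG-7-[(triisopropylsilyl)oxy]chroman-5-ol
Product: 29 (2R,3R)-5,7-bis(benzyloxy)-6-[(1R,2S)-2-(methoxymethoxy)-3-ArP-1-ArG-propyl]-3-(methoxymethoxy)-2-ArG-chroman, via diphenol 28 (not isolated)
Conditions: Bu4NF, THF, 0 °C; then BnBr, K2CO3, DMF, rt
Reagents that add atoms: benzyl bromide, BrCc1ccccc1
Why: Fluoride cleaves the aryl silyl ether and the resulting 5,7-diphenol 28 is O-benzylated in the same flask by a Williamson reaction, the secondary MOM ethers being inert to both reagents.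

Step 18
Reactants: 29 (2R,3R)-5,7-bis(benzyloxy)-6-[(1R,2S)-2-(methoxymethoxy)-3-ArP-1-ArG-propyl]-3-(methoxymethoxy)-2-ArG-chroman
Product: 30 (2R,3R)-5,7-bis(benzyloxy)-6-[(1R,2S)-2-hydroxy-3-ArP-1-ArG-propyl]-2-ArG-chroman-3-ol
Conditions: conc aq HCl (0.2 equiv), MeOH–THF (2:1), 45 °C
Reagents that add atoms: none
Why: Acid-catalysed transacetalisation to methanol removes both MOM groups as dimethoxymethane, while benzyl aryl ethers and the chroman should survive dilute acid at this temperature.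

Step 19
Reactants: 30 (2R,3R)-5,7-bis(benzyloxy)-6-[(1R,2S)-2-hydroxy-3-ArP-1-ArG-propyl]-2-ArG-chroman-3-ol; 31 3,4,5-tris(benzyloxy)benzoic acid
Product: 32 (2R,3R)-5,7-bis(benzyloxy)-6-[(1R,2S)-2-(ArG-carbonyloxy)-3-ArP-1-ArG-propyl]-2-ArG-chroman-3-yl 3,4,5-tris(benzyloxy)benzoate
Conditions: 31 (3 equiv), DCC, DMAP, CH2Cl2, rt → 40 °C
Reagents that add atoms: none
Why: Steglich esterification (carbodiimide activation and acyl transfer through the acylpyridinium ion) should acylate both hindered secondary alcohols with retention, all phenols being benzylated.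

Step 20
Reactants: 32 (2R,3R)-5,7-bis(benzyloxy)-6-[(1R,2S)-2-(ArG-carbonyloxy)-3-ArP-1-ArG-propyl]-2-ArG-chroman-3-yl 3,4,5-tris(benzyloxy)benzoate
Product: 33 CNP0240551.2
Conditions: H2 (1 atm), Pd(OH)2/C, THF–MeOH (1:1), rt; filtered and handled under argon
Reagents that add atoms: none
Why: Heterogeneous hydrogenolysis of the seventeen benzyl aryl ethers over palladium hydroxide should liberate the polyphenol, the alkyl galloyl esters and the cyclic benzylic C2–O1 bond being much slower to cleave under these neutral conditions.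

**Compound list**

1 | 2,4,6-trihydroxybenzaldehyde | O=Cc1c(O)cc(O)cc1O | starting material
2 | 2,4,6-tris(benzyloxy)benzaldehyde | O=Cc1c(OCc2ccccc2)cc(OCc2ccccc2)cc1OCc1ccccc1 | intermediate
3 | 1,3,5-tris(benzyloxy)-2-(2-methoxyethenyl)benzene (E/Z mixture) | COC=Cc1c(OCc2ccccc2)cc(OCc2ccccc2)cc1OCc1ccccc1 | intermediate
4 | 2-[2,4,6-tris(benzyloxy)phenyl]acetaldehyde | O=CCc1c(OCc2ccccc2)cc(OCc2ccccc2)cc1OCc1ccccc1 | intermediate
5 | 3,4,5-tris(benzyloxy)benzaldehyde | O=Cc1cc(OCc2ccccc2)c(OCc2ccccc2)c(OCc2ccccc2)c1 | starting material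
6 | (S)-1-ArG-3-(trimethylsilyl)prop-2-yn-1-ol | O[C@@H](c1cc(OCc2ccccc2)c(OCc2ccccc2)c(OCc2ccccc2)c1)C#C[Si](C)(C)C | intermediate
7 | (S)-1-ArG-3-(trimethylsilyl)prop-2-yn-1-yl methanesulfonate | CS(=O)(=O)O[C@@H](c1cc(OCc2ccccc2)c(OCc2ccccc2)c(OCc2ccccc2)c1)C#C[Si](C)(C)C | intermediate
8 | (M)-[3-ArG-1-(trimethylsilyl)propa-1,2-dien-1-yl]indium iodide methanesulfonate (allenylindium, trivalent indium) | C[Si](C)(C)C([In](I)OS(C)(=O)=O)=[C@@]=C([H])c1cc(OCc2ccccc2)c(OCc2ccccc2)c(OCc2ccccc2)c1 | intermediate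
9 | (2S,3R)-1-ArP-3-ArG-5-(trimethylsilyl)pent-4-yn-2-ol (anti) | C[Si](C)(C)C#C[C@@H](c8cc(OCc9ccccc9)c(OCc9ccccc9)c(OCc9ccccc9)c8)[C@@H](O)Cc8c(OCc9ccccc9)cc(OCc9ccccc9)cc8OCc8ccccc8 | intermediate
10 | [(3R,4S)-4-(methoxymethoxy)-5-ArP-3-ArG-pent-1-yn-1-yl]trimethylsilane | C[Si](C)(C)C#C[C@@H](c8cc(OCc9ccccc9)c(OCc9ccccc9)c(OCc9ccccc9)c8)[C@@H](OCOC)Cc8c(OCc9ccccc9)cc(OCc9ccccc9)cc8OCc8ccccc8 | intermediate
11 | (3S,4S)-4-(methoxymethoxy)-5-ArP-3-ArG-pent-1-yne | C#C[C@@H](c8cc(OCc9ccccc9)c(OCc9ccccc9)c(OCc9ccccc9)c8)[C@@H](OCOC)Cc8c(OCc9ccccc9)cc(OCc9ccccc9)cc8OCc8ccccc8 | intermediate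
12 | lithium acetylide of 11 | [Li]C#C[C@@H](c8cc(OCc9ccccc9)c(OCc9ccccc9)c(OCc9ccccc9)c8)[C@@H](OCOC)Cc8c(OCc9ccccc9)cc(OCc9ccccc9)cc8OCc8ccccc8 | intermediate
13 | lithium ynolate derived from 11 | [Li]OC#C[C@@H](c8cc(OCc9ccccc9)c(OCc9ccccc9)c(OCc9ccccc9)c8)[C@@H](OCOC)Cc8c(OCc9ccccc9)cc(OCc9ccccc9)cc8OCc8ccccc8 | intermediate
14 | triisopropyl{[(3R,4S)-4-(methoxymethoxy)-5-ArP-3-ArG-pent-1-yn-1-yl]oxy}silane | CC(C)[Si](C(C)C)(C(C)C)OC#C[C@@H](c8cc(OCc9ccccc9)c(OCc9ccccc9)c(OCc9ccccc9)c8)[C@@H](OCOC)Cc8c(OCc9ccccc9)cc(OCc9ccccc9)cc8OCc8ccccc8 | intermediate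
15 | (1R,2R)-2-(methoxymethoxy)-1-ArG-but-3-en-1-ol | C=C[C@@H](OCOC)[C@H](O)c1cc(OCc2ccccc2)c(OCc2ccccc2)c(OCc2ccccc2)c1 | intermediate
16 | (5R,6R)-5-(methoxymethoxy)-6-ArG-oxan-2-ol (both anomers) | OC1CC[C@@H](OCOC)[C@@H](c2cc(OCc3ccccc3)c(OCc3ccccc3)c(OCc3ccccc3)c2)O1 | intermediate
17 | (5R,6R)-5-(methoxymethoxy)-6-ArG-oxan-2-one | O=C1CC[C@@H](OCOC)[C@@H](c2cc(OCc3ccccc3)c(OCc3ccccc3)c(OCc3ccccc3)c2)O1 | intermediate
18 | (2R,3R)-3-(methoxymethoxy)-2-ArG-3,4-dihydro-2H-pyran-6-yl diphenyl phosphate | O=P(Oc1ccccc1)(Oc1ccccc1)OC1=CC[C@@H](OCOC)[C@@H](c2cc(OCc3ccccc3)c(OCc3ccccc3)c(OCc3ccccc3)c2)O1 | intermediate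
19 | (2R,3R)-6-(1-ethoxyethenyl)-3-(methoxymethoxy)-2-ArG-3,4-dihydro-2H-pyran | CCOC(=C)C1=CC[C@@H](OCOC)[C@@H](c2cc(OCc3ccccc3)c(OCc3ccccc3)c(OCc3ccccc3)c2)O1 | intermediate
20 | 1-[(2R,3R)-3-(methoxymethoxy)-2-ArG-3,4-dihydro-2H-pyran-6-yl]ethan-1-one | CC(=O)C1=CC[C@@H](OCOC)[C@@H](c2cc(OCc3ccccc3)c(OCc3ccccc3)c(OCc3ccccc3)c2)O1 | intermediate
21 | 4,4,4-trifluoro-1-[(2R,3R)-3-(methoxymethoxy)-2-ArG-3,4-dihydro-2H-pyran-6-yl]butane-1,3-dione | O=C(CC(=O)C(F)(F)F)C1=CC[C@@H](OCOC)[C@@H](c2cc(OCc3ccccc3)c(OCc3ccccc3)c(OCc3ccccc3)c2)O1 | intermediate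
22 | 2-diazo-1-[(2R,3R)-3-(methoxymethoxy)-2-ArG-3,4-dihydro-2H-pyran-6-yl]ethan-1-one | [N-]=[N+]=CC(=O)C1=CC[C@@H](OCOC)[C@@H](c2cc(OCc3ccccc3)c(OCc3ccccc3)c(OCc3ccccc3)c2)O1 | intermediate
23 | 2-[(2R,3R)-3-(methoxymethoxy)-2-ArG-3,4-dihydro-2H-pyran-6-yl]ethen-1-one (vinylketene) | O=C=CC1=CC[C@@H](OCOC)[C@@H](c2cc(OCc3ccccc3)c(OCc3ccccc3)c(OCc3ccccc3)c2)O1 | intermediate
24 | 2-[(1R,2S)-2-(methoxymethoxy)-3-ArP-1-ArG-propyl]-4-[(2R,3R)-3-(methoxymethoxy)-2-ArG-3,4-dihydro-2H-pyran-6-yl]-3-[(triisopropylsilyl)oxy]cyclobut-2-en-1-one (ring C4 unassigned) | COCO[C@@H](Cc8c(OCc9ccccc9)cc(OCc9ccccc9)cc8OCc8ccccc8)[C@H](c8cc(OCc9ccccc9)c(OCc9ccccc9)c(OCc9ccccc9)c8)C1=C(O[Si](C(C)C)(C(C)C)C(C)C)C(C1=O)C1=CC[C@@H](OCOC)[C@@H](c8cc(OCc9ccccc9)c(OCc9ccccc9)c(OCc9ccccc9)c8)O1 | intermediate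
25 | dienylketene from ring opening of 24 (ketene and dihydropyranyl cis on the central C=C) | COCO[C@@H](Cc8c(OCc9ccccc9)cc(OCc9ccccc9)cc8OCc8ccccc8)[C@H](c8cc(OCc9ccccc9)c(OCc9ccccc9)c(OCc9ccccc9)c8)C(=C=O)/C(O[Si](C(C)C)(C(C)C)C(C)C)=C\C1=CC[C@@H](OCOC)[C@@H](c8cc(OCc9ccccc9)c(OCc9ccccc9)c(OCc9ccccc9)c8)O1 | intermediate
26 | 4a,5-dihydro-5-oxo tautomer of 27 (cyclohexa-2,4-dienone, C4a unassigned) | COCO[C@@H](Cc8c(OCc9ccccc9)cc(OCc9ccccc9)cc8OCc8ccccc8)[C@H](c8cc(OCc9ccccc9)c(OCc9ccccc9)c(OCc9ccccc9)c8)C1=C(O[Si](C(C)C)(C(C)C)C(C)C)C=C2C(C1=O)C[C@@H](OCOC)[C@@H](c8cc(OCc9ccccc9)c(OCc9ccccc9)c(OCc9ccccc9)c8)O2 | intermediate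
27 | (2R,3R)-6-[(1R,2S)-2-(methoxymethoxy)-3-ArP-1-ArG-propyl]-3-(methoxymethoxy)-2-ArG-7-[(triisopropylsilyl)oxy]chroman-5-ol | COCO[C@@H](Cc8c(OCc9ccccc9)cc(OCc9ccccc9)cc8OCc8ccccc8)[C@H](c8cc(OCc9ccccc9)c(OCc9ccccc9)c(OCc9ccccc9)c8)c1c(O[Si](C(C)C)(C(C)C)C(C)C)cc2c(c1O)C[C@@H](OCOC)[C@@H](c8cc(OCc9ccccc9)c(OCc9ccccc9)c(OCc9ccccc9)c8)O2 | intermediate
28 | (2R,3R)-6-[(1R,2S)-2-(methoxymethoxy)-3-ArP-1-ArG-propyl]-3-(methoxymethoxy)-2-ArG-chroman-5,7-diol | COCO[C@@H](Cc8c(OCc9ccccc9)cc(OCc9ccccc9)cc8OCc8ccccc8)[C@H](c8cc(OCc9ccccc9)c(OCc9ccccc9)c(OCc9ccccc9)c8)c1c(O)cc2c(c1O)C[C@@H](OCOC)[C@@H](c8cc(OCc9ccccc9)c(OCc9ccccc9)c(OCc9ccccc9)c8)O2 | intermediate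
29 | (2R,3R)-5,7-bis(benzyloxy)-6-[(1R,2S)-2-(methoxymethoxy)-3-ArP-1-ArG-propyl]-3-(methoxymethoxy)-2-ArG-chroman | COCO[C@@H](Cc8c(OCc9ccccc9)cc(OCc9ccccc9)cc8OCc8ccccc8)[C@H](c8cc(OCc9ccccc9)c(OCc9ccccc9)c(OCc9ccccc9)c8)c1c(OCc9ccccc9)cc2c(c1OCc9ccccc9)C[C@@H](OCOC)[C@@H](c8cc(OCc9ccccc9)c(OCc9ccccc9)c(OCc9ccccc9)c8)O2 | intermediate
30 | (2R,3R)-5,7-bis(benzyloxy)-6-[(1R,2S)-2-hydroxy-3-ArP-1-ArG-propyl]-2-ArG-chroman-3-ol | O[C@@H](Cc8c(OCc9ccccc9)cc(OCc9ccccc9)cc8OCc8ccccc8)[C@H](c8cc(OCc9ccccc9)c(OCc9ccccc9)c(OCc9ccccc9)c8)c1c(OCc9ccccc9)cc2c(c1OCc9ccccc9)C[C@@H](O)[C@@H](c8cc(OCc9ccccc9)c(OCc9ccccc9)c(OCc9ccccc9)c8)O2 | intermediate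
31 | 3,4,5-tris(benzyloxy)benzoic acid | OC(=O)c1cc(OCc2ccccc2)c(OCc2ccccc2)c(OCc2ccccc2)c1 | starting material
32 | (2R,3R)-5,7-bis(benzyloxy)-6-[(1R,2S)-2-(ArG-carbonyloxy)-3-ArP-1-ArG-propyl]-2-ArG-chroman-3-yl 3,4,5-tris(benzyloxy)benzoate | O=C(c8cc(OCc9ccccc9)c(OCc9ccccc9)c(OCc9ccccc9)c8)O[C@@H](Cc8c(OCc9ccccc9)cc(OCc9ccccc9)cc8OCc8ccccc8)[C@H](c8cc(OCc9ccccc9)c(OCc9ccccc9)c(OCc9ccccc9)c8)c1c(OCc9ccccc9)cc2c(c1OCc9ccccc9)C[C@@H](OC(=O)c8cc(OCc9ccccc9)c(OCc9ccccc9)c(OCc9ccccc9)c8)[C@@H](c8cc(OCc9ccccc9)c(OCc9ccccc9)c(OCc9ccccc9)c8)O2 | intermediate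
33 | CNP0240551.2: (2R,3R)-5,7-dihydroxy-6-[(1R,2S)-2-(3,4,5-trihydroxybenzoyloxy)-3-(2,4,6-trihydroxyphenyl)-1-(3,4,5-trihydroxyphenyl)propyl]-2-(3,4,5-trihydroxyphenyl)chroman-3-yl 3,4,5-trihydroxybenzoate | O=C(O[C@@H](Cc1c(O)cc(O)cc1O)[C@H](c1cc(O)c(O)c(O)c1)c1c(O)cc2c(c1O)C[C@@H](OC(=O)c1cc(O)c(O)c(O)c1)[C@@H](c1cc(O)c(O)c(O)c1)O2)c1cc(O)c(O)c(O)c1 | target

**Step count and risks**

Total: 20 steps. Longest linear sequence: 12 steps (1, 2, 3, 6, 7, 8, 9, 16, 17, 18, 19, 20).

The three steps most likely to fail: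

Step 16. What may go wrong: the many benzyl ether chromophores and the product phenol may compete for light, the excited diazo ketone may be diverted into carbene chemistry, and the ynol ether may degrade under irradiation, so that ketene formation and alkyne capture no longer keep pace. Fallback: ketene generation is separated from the alkyne and taken out of the photoreactor. Setting out from 22, a silver-catalysed Wolff rearrangement in the dark (AgO2CPh, Et3N, THF–H2O) lets water trap the ketene as 2-[(2R,3R)-3-(methoxymethoxy)-2-ArG-3,4-dihydro-2H-pyran-6-yl]acetic acid F1. 1-Chloro-N,N,2-trimethylprop-1-en-1-amine in CH2Cl2 converts it under neutral conditions into 2-[(2R,3R)-3-(methoxymethoxy)-2-ArG-3,4-dihydro-2H-pyran-6-yl]acetyl chloride F2. Slow addition of F2 to Et3N and 14 in toluene at rt regenerates vinylketene 23 by dehydrochlorination without light or metal, and warming to 90 °C carries the same [2+2]/4π/6π sequence through, rejoining the route at 27.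

Step 6. What may go wrong: the benzylic propargylic mesylate may ionise and racemise, or decompose, before zerovalent palladium captures it, and the anti/syn preference may be weak with an α-unbranched, enolisable aldehyde. Fallback: an isolable, configurationally stable allenylboron reagent replaces the transient allenylindium. Setting out from 6, methyl chloroformate and pyridine give methyl (S)-1-ArG-3-(trimethylsilyl)prop-2-yn-1-yl carbonate F3. Copper-catalysed anti-SN2′ borylation (CuOt-Bu, Xantphos, B2pin2, THF) then gives (P)-4,4,5,5-tetramethyl-2-[3-ArG-1-(trimethylsilyl)propa-1,2-dien-1-yl]-1,3,2-dioxaborolane F4, which can be purified and assayed. Heating F4 with 4 in toluene adds it through a closed six-membered transition state syn to boron; this should give the same anti adduct and rejoins the route at 9 after work-up.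

Step 14. What may go wrong: transmetalation to the hindered, electron-rich ketene acetal phosphate may be slow, and the acid used to unmask the acetyl group may also hydrate or open the cyclic enol ether. Fallback: the acyl group is introduced at the carbonyl oxidation level and no acid is used. Setting out from 18, palladium-catalysed aminocarbonylation (Pd(PPh3)4, CO 1 atm, MeNHOMe·HCl, Et3N, DMF, 50 °C) gives (2R,3R)-N-methoxy-3-(methoxymethoxy)-N-methyl-2-ArG-3,4-dihydro-2H-pyran-6-carboxamide F5. MeMgBr in THF at −20 °C converts F5 through its stable chelate into methyl ketone 20, where the route is rejoined.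

**Further compounds**

F1 | step 16 | 2-[(2R,3R)-3-(methoxymethoxy)-2-ArG-3,4-dihydro-2H-pyran-6-yl]acetic acid | OC(=O)CC1=CC[C@@H](OCOC)[C@@H](c2cc(OCc3ccccc3)c(OCc3ccccc3)c(OCc3ccccc3)c2)O1
F2 | step 16 | 2-[(2R,3R)-3-(methoxymethoxy)-2-ArG-3,4-dihydro-2H-pyran-6-yl]acetyl chloride | ClC(=O)CC1=CC[C@@H](OCOC)[C@@H](c2cc(OCc3ccccc3)c(OCc3ccccc3)c(OCc3ccccc3)c2)O1
F3 | step 6 | methyl (S)-1-ArG-3-(trimethylsilyl)prop-2-yn-1-yl carbonate | COC(=O)O[C@@H](c1cc(OCc2ccccc2)c(OCc2ccccc2)c(OCc2ccccc2)c1)C#C[Si](C)(C)C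
F4 | step 6 | (P)-4,4,5,5-tetramethyl-2-[3-ArG-1-(trimethylsilyl)propa-1,2-dien-1-yl]-1,3,2-dioxaborolane | C[Si](C)(C)C(B1OC(C)(C)C(C)(C)O1)=[C@@]=C([H])c1cc(OCc2ccccc2)c(OCc2ccccc2)c(OCc2ccccc2)c1
F5 | step 14 | (2R,3R)-N-methoxy-3-(methoxymethoxy)-N-methyl-2-ArG-3,4-dihydro-2H-pyran-6-carboxamide | CON(C)C(=O)C1=CC[C@@H](OCOC)[C@@H](c2cc(OCc3ccccc3)c(OCc3ccccc3)c(OCc3ccccc3)c2)O1
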